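The benzenoid ring A of the 8‑hydroxyisochroman‑1‑one core is cut at C6–C7 and C4a–C8a, the lactone ring B at C1–O2. C1, C8a, C8 and C7 then form an acetoacetate unit, and C6, C5, C4a, C4, C3 with O2 a 5‑oxygenated 3‑oxoaldehyde, which is a (2R)‑2‑alkyl‑2,3‑dihydro‑4H‑pyran‑4‑one available by asymmetric hetero‑Diels–Alder reaction. In one operation Me3SiOTf should join this pyranone to a 1,3‑bis(silyloxy)diene: conjugate addition at C6, expulsion of the ring oxygen, aldol aromatisation of ring A and lactonisation of ring B, with no oxidant and C3 untouched. (S)‑Propylene oxide supplies the side‑chain carbinol; esterification with benzyl‑protected (R)‑mevalonic acid, C5 oxygenation and hydrogenolysis finish the synthesis.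

Key step: step 7

Remark 1: locants C1–C8a and the ring letters refer to the isochroman‑1‑one core of the target throughout.
Remark 2 (assumption): in step 4, L is the dianion of (1S,2R)‑1‑{[3‑(1‑adamantyl)‑2‑hydroxy‑5‑methylphenyl]methylideneamino}indan‑2‑ol. The complex [Cr(L)Cl] (C27H29ClCrNO2) contains trivalent chromium. Its (1S,2R) antipode is assumed, from the facial model of this catalyst family, to be the one that attacks the Si face of the aldehyde.

Step 1
Reactants: 1 (S)‑propylene oxide; 2 but‑3‑en‑1‑ylmagnesium bromide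
Product: 3 (2S)‑hept‑6‑en‑2‑ol
Conditions: CuI (10 mol%), THF, −40 → 0 °C; then 1 M aq. HCl
Reagents that add atoms: none
Why: Copper‑catalysed Grignard opening of a terminal epoxide is an SN2 attack at the unsubstituted carbon, so the C–O stereocentre of 1 passes into 3 unchanged as S.

Step 2
Reactants: 3 (2S)‑hept‑6‑en‑2‑ol
Product: 4 tert‑butyl[(2S)‑hept‑6‑en‑2‑yloxy]dimethylsilane
Conditions: TBSCl, imidazole, DMF, 23 °C
Reagents that add atoms: tert‑butyldimethylsilyl chloride, CC(C)(C)[Si](C)(C)Cl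
Why: Standard silylation of a secondary alcohol masks the carbinol, which would otherwise form a lactol with the aldehyde of step 3.

Step 3
Reactants: 4 tert‑butyl[(2S)‑hept‑6‑en‑2‑yloxy]dimethylsilane
Product: 6 (5S)‑5‑(tert‑butyldimethylsilyloxy)hexanal, via secondary ozonide 5 (not isolated)
Conditions: O3, CH2Cl2, −78 °C; then PPh3, −78 → 23 °C
Reagents that add atoms: ozone, [O-][O+]=O
Why: Ozonolysis of the terminal alkene with reductive work‑up should give the aldehyde without touching the silyl ether or the stereocentre.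

Step 4
Reactants: 6 (5S)‑5‑(tert‑butyldimethylsilyloxy)hexanal; 7 (E)‑1‑methoxy‑3‑(trimethylsilyloxy)buta‑1,3‑diene
Product: 9 (2R)‑2‑[(4S)‑4‑(tert‑butyldimethylsilyloxy)pentyl]‑2,3‑dihydro‑4H‑pyran‑4‑one, via silyl enol ether cycloadduct 8 (not isolated)
Conditions: (1S,2R)‑[Cr(L)Cl] (5 mol%), 4 Å MS, t‑BuOMe, 23 °C; then CF3CO2H (cat.), CH2Cl2, 0 °C
Reagents that add atoms: none
Why: Catalytic enantioselective hetero‑Diels–Alder reaction of an unbranched aldehyde with a 1‑alkoxy‑3‑silyloxydiene, followed by acid‑induced loss of methanol and the silyl group, should give the dihydropyranone; attack on the Si face of the aldehyde, imposed by the catalyst antipode, sets the new centre (later C3) as R, the remote S centre having no influence.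

Step 5
Reactants: 10 methyl acetoacetate
Product: 11 methyl 3‑(trimethylsilyloxy)but‑2‑enoate (E/Z mixture)
Conditions: Me3SiCl, Et3N, hexane, 23 °C
Reagents that add atoms: trimethylsilyl chloride, C[Si](C)(C)Cl
Why: O‑Silylation of the enol form of a β‑keto ester gives the mono silyl enol ether.

Step 6
Reactants: 11 methyl 3‑(trimethylsilyloxy)but‑2‑enoate
Product: 12 1‑methoxy‑1,3‑bis(trimethylsilyloxy)buta‑1,3‑diene
Conditions: LiN(i‑Pr)2, THF, −78 °C; then Me3SiCl, −78 → 0 °C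
Reagents that add atoms: trimethylsilyl chloride, C[Si](C)(C)Cl
Why: γ‑Deprotonation of the vinylogous ester and O‑silylation of the dienolate is the usual two‑step access to this acetoacetate dianion equivalent.

Step 7
Reactants: 9 (2R)‑2‑[(4S)‑4‑(tert‑butyldimethylsilyloxy)pentyl]‑2,3‑dihydro‑4H‑pyran‑4‑one; 12 1‑methoxy‑1,3‑bis(trimethylsilyloxy)buta‑1,3‑diene
Product: 16 (3R)‑3‑[(4S)‑4‑(tert‑butyldimethylsilyloxy)pentyl]‑8‑hydroxyisochroman‑1‑one, via Michael adduct 13 (not isolated), via ring‑opened enone 14 (not isolated), via salicylate ester 15 (not isolated)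
Conditions: Me3SiOTf (1.3 equiv), CH2Cl2, −78 °C, 30 min; then 12 (2.0 equiv), −78 → 23 °C, 12 h; then 1 M aq. HCl, 0 °C, 15 min
Reagents that add atoms: none
Why: Proposed new method: O‑silylation of the vinylogous ester 9 gives a 4‑silyloxy oxocarbenium ion, to which the terminal carbon of 12 adds at C6 (Mukaiyama–Michael addition, anti to the C3 substituent) to give 13; its ring silyl enol ether lies only between C4a and C5, so O2–C6–C5=C4a–OSiMe3 is a vinylogous O,O‑acetal that the regenerated Me3SiOTf should ionise at C6–O2 on warming, giving enone 14 with the C3 oxygen capped as a silyl ether. The closest known reaction types are the silyl triflate‑promoted addition of silyl enol ethers to 2,3‑dihydro‑4H‑pyran‑4‑ones (2,6‑trans tetrahydropyranones) and the domino sequence of chromones with 1,3‑bis(silyloxy)dienes (1,4‑addition, retro‑oxa‑Michael opening, aldol condensation, lactonisation to benzo‑fused lactones); new here is a silylated alkoxide in place of a phenoxide as the leaving group. Ring A closes by a 6‑(enolendo)‑exo‑trig Mukaiyama aldol addition of C8a to the silyl‑activated C4a ketone, followed by loss of Me3SiOH and enolisation of C8, so no oxidant is needed; ring B closes 6‑exo‑trig when the C3 oxygen attacks the ester carbon, under the silyl triflate or in the acidic work‑up. No stereocentre is created in 16 (the C6 centre of 13 is transient), and C3 is carried through because its C–O bond is never broken. The step needs three selectivities: bond formation through the diene terminus at C6 (inherent to both partners), ring opening on the C6 side only (secured by the position of the kinetic silyl enol ether, provided no amine base and no free TfOH equilibrate it before ring A is aromatic; excess 12 scavenges TfOH and also protects the side‑chain silyl ether), and a Z C5=C6 bond for closure, which the doubly activated C7 methylene should supply by reversible dienol ether formation.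

Step 8
Reactants: 16 (3R)‑3‑[(4S)‑4‑(tert‑butyldimethylsilyloxy)pentyl]‑8‑hydroxyisochroman‑1‑one
Product: 17 (3R)‑8‑hydroxy‑3‑[(4S)‑4‑hydroxypentyl]isochroman‑1‑one
Conditions: 48% aq. HF, MeCN, 0 → 23 °C
Reagents that add atoms: none
Why: Acidic fluoride desilylation cleaves the secondary silyl ether, while the lactone and the hydrogen‑bonded phenol are inert.

Step 9
Reactants: 18 (R)‑mevalonolactone
Product: 20 (3R)‑5‑(benzyloxy)‑3‑hydroxy‑3‑methylpentanoic acid, via potassium mevalonate 19 (not isolated)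
Conditions: KOH (1.0 equiv), H2O, 23 °C, then evaporate; NaH (1.1 equiv), BnBr (1.05 equiv), Bu4NI (cat.), DMF, 0 → 23 °C; then 1 M aq. HCl to pH 3
Reagents that add atoms: potassium hydroxide, [K+].[OH-]; benzyl bromide, BrCc1ccccc1
Why: Saponification opens the lactone, and Williamson etherification with one equivalent of base and halide should take place at the more acidic, unhindered primary alkoxide and spare the tertiary hydroxyl and the weakly nucleophilic carboxylate; the quaternary stereocentre is not involved.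

Step 10
Reactants: 17 (3R)‑8‑hydroxy‑3‑[(4S)‑4‑hydroxypentyl]isochroman‑1‑one; 20 (3R)‑5‑(benzyloxy)‑3‑hydroxy‑3‑methylpentanoic acid
Product: 21 (2S)‑5‑[(3R)‑8‑hydroxy‑1‑oxoisochroman‑3‑yl]pentan‑2‑yl (3R)‑5‑(benzyloxy)‑3‑hydroxy‑3‑methylpentanoate
Conditions: 20 (1.3 equiv), EDC·HCl, DMAP (cat.), CH2Cl2, 0 → 23 °C
Reagents that add atoms: none
Why: Steglich esterification acylates the secondary alcohol with retention at all centres; the C8 phenol is deactivated by its hydrogen bond to the lactone carbonyl and the tertiary hydroxyl of 20 is too hindered to compete.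

Step 11
Reactants: 21 (2S)‑5‑[(3R)‑8‑hydroxy‑1‑oxoisochroman‑3‑yl]pentan‑2‑yl (3R)‑5‑(benzyloxy)‑3‑hydroxy‑3‑methylpentanoate
Product: 23 (2S)‑5‑[(3R)‑5,8‑dihydroxy‑1‑oxoisochroman‑3‑yl]pentan‑2‑yl (3R)‑5‑(benzyloxy)‑3‑hydroxy‑3‑methylpentanoate, via para‑quinone 22 (not isolated)
Conditions: PhI(OCOCF3)2 (2.2 equiv), MeCN–H2O (2:1), 0 °C; then aq. Na2S2O4
Reagents that add atoms: water, O
Why: Hypervalent iodine oxidation of a para‑unsubstituted phenol in aqueous MeCN delivers oxygen from water to C5 and runs on to the para‑quinone, which is reduced in the work‑up so that neither the sensitive acylquinone nor iodobenzene and acid reach the last step.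

Step 12
Reactants: 23 (2S)‑5‑[(3R)‑5,8‑dihydroxy‑1‑oxoisochroman‑3‑yl]pentan‑2‑yl (3R)‑5‑(benzyloxy)‑3‑hydroxy‑3‑methylpentanoate
Product: 24 aspergimarin C, (2S)‑5‑[(3R)‑5,8‑dihydroxy‑1‑oxoisochroman‑3‑yl]pentan‑2‑yl (3R)‑3,5‑dihydroxy‑3‑methylpentanoate
Conditions: H2 (1 atm), Pd/C (10 wt%), EtOAc, 23 °C
Reagents that add atoms: none
Why: Hydrogenolysis of the benzyl ether under neutral conditions frees the primary alcohol without acid or base that could make the 5‑hydroxy ester lactonise; no stereocentre is affected.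

Compound list
1 | (S)‑propylene oxide, (2S)‑2‑methyloxirane | C[C@H]1CO1 | starting material
2 | but‑3‑en‑1‑ylmagnesium bromide | C=CCC[Mg]Br | starting material
3 | (2S)‑hept‑6‑en‑2‑ol | C[C@@H](CCCC=C)O | intermediate
4 | tert‑butyl[(2S)‑hept‑6‑en‑2‑yloxy]dimethylsilane | C[C@@H](CCCC=C)O[Si](C)(C)C(C)(C)C | intermediate
5 | 3‑[(4S)‑4‑(tert‑butyldimethylsilyloxy)pentyl]‑1,2,4‑trioxolane (both epimers at the ring carbon) | C[C@@H](CCCC1OCOO1)O[Si](C)(C)C(C)(C)C | intermediate (not isolated)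
6 | (5S)‑5‑(tert‑butyldimethylsilyloxy)hexanal | C[C@@H](CCCC=O)O[Si](C)(C)C(C)(C)C | intermediate
7 | (E)‑1‑methoxy‑3‑(trimethylsilyloxy)buta‑1,3‑diene | CO/C=C/C(=C)O[Si](C)(C)C | starting material
8 | (2R)‑2‑[(4S)‑4‑(tert‑butyldimethylsilyloxy)pentyl]‑6‑methoxy‑4‑(trimethylsilyloxy)‑3,6‑dihydro‑2H‑pyran (either configuration at the acetal carbon) | C[C@@H](CCC[C@@H]1CC(O[Si](C)(C)C)=CC(OC)O1)O[Si](C)(C)C(C)(C)C | intermediate (not isolated)
9 | (2R)‑2‑[(4S)‑4‑(tert‑butyldimethylsilyloxy)pentyl]‑2,3‑dihydro‑4H‑pyran‑4‑one | C[C@@H](CCC[C@@H]1CC(=O)C=CO1)O[Si](C)(C)C(C)(C)C | intermediate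
10 | methyl acetoacetate | COC(=O)CC(C)=O | starting material
11 | methyl 3‑(trimethylsilyloxy)but‑2‑enoate (E/Z mixture) | COC(=O)C=C(C)O[Si](C)(C)C | intermediate
12 | 1‑methoxy‑1,3‑bis(trimethylsilyloxy)buta‑1,3‑diene | COC(O[Si](C)(C)C)=CC(=C)O[Si](C)(C)C | intermediate
13 | methyl 4‑[(2R,6R)‑6‑[(4S)‑4‑(tert‑butyldimethylsilyloxy)pentyl]‑4‑(trimethylsilyloxy)‑5,6‑dihydro‑2H‑pyran‑2‑yl]‑3‑(trimethylsilyloxy)but‑2‑enoate (2,6‑trans) | C[C@@H](CCC[C@@H]1CC(O[Si](C)(C)C)=C[C@@H](CC(O[Si](C)(C)C)=CC(=O)OC)O1)O[Si](C)(C)C(C)(C)C | intermediate (not isolated)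
14 | methyl (5Z,9R,13S)‑13‑(tert‑butyldimethylsilyloxy)‑7‑oxo‑3,9‑bis(trimethylsilyloxy)tetradeca‑2,5‑dienoate | C[C@@H](CCC[C@H](CC(=O)/C=C\CC(O[Si](C)(C)C)=CC(=O)OC)O[Si](C)(C)C)O[Si](C)(C)C(C)(C)C | intermediate (not isolated)
15 | methyl 2‑[(2R,6S)‑6‑(tert‑butyldimethylsilyloxy)‑2‑(trimethylsilyloxy)heptyl]‑6‑hydroxybenzoate | C[C@@H](CCC[C@H](Cc1cccc(O)c1C(=O)OC)O[Si](C)(C)C)O[Si](C)(C)C(C)(C)C | intermediate (not isolated)
16 | (3R)‑3‑[(4S)‑4‑(tert‑butyldimethylsilyloxy)pentyl]‑8‑hydroxyisochroman‑1‑one | C[C@@H](CCC[C@@H]1Cc2cccc(O)c2C(=O)O1)O[Si](C)(C)C(C)(C)C | intermediate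
17 | (3R)‑8‑hydroxy‑3‑[(4S)‑4‑hydroxypentyl]isochroman‑1‑one | C[C@@H](CCC[C@@H]1Cc2cccc(O)c2C(=O)O1)O | intermediate
18 | (R)‑mevalonolactone, (4R)‑4‑hydroxy‑4‑methyloxan‑2‑one | C[C@@]1(O)CCOC(=O)C1 | starting material
19 | potassium (3R)‑3,5‑dihydroxy‑3‑methylpentanoate | C[C@@](CC(=O)[O-])(O)CCO.[K+] | intermediate (not isolated)
20 | (3R)‑5‑(benzyloxy)‑3‑hydroxy‑3‑methylpentanoic acid | C[C@@](CC(=O)O)(O)CCOCc1ccccc1 | intermediate
21 | (2S)‑5‑[(3R)‑8‑hydroxy‑1‑oxoisochroman‑3‑yl]pentan‑2‑yl (3R)‑5‑(benzyloxy)‑3‑hydroxy‑3‑methylpentanoate | C[C@@H](CCC[C@@H]1Cc2cccc(O)c2C(=O)O1)OC(=O)C[C@](C)(O)CCOCc1ccccc1 | intermediate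
22 | (2S)‑5‑[(3R)‑1,5,8‑trioxo‑3,4,5,8‑tetrahydro‑1H‑isochromen‑3‑yl]pentan‑2‑yl (3R)‑5‑(benzyloxy)‑3‑hydroxy‑3‑methylpentanoate | C[C@@H](CCC[C@@H]1CC2=C(C(=O)C=CC2=O)C(=O)O1)OC(=O)C[C@](C)(O)CCOCc1ccccc1 | intermediate (not isolated)
23 | (2S)‑5‑[(3R)‑5,8‑dihydroxy‑1‑oxoisochroman‑3‑yl]pentan‑2‑yl (3R)‑5‑(benzyloxy)‑3‑hydroxy‑3‑methylpentanoate | C[C@@H](CCC[C@@H]1Cc2c(O)ccc(O)c2C(=O)O1)OC(=O)C[C@](C)(O)CCOCc1ccccc1 | intermediate
24 | aspergimarin C, (2S)‑5‑[(3R)‑5,8‑dihydroxy‑1‑oxoisochroman‑3‑yl]pentan‑2‑yl (3R)‑3,5‑dihydroxy‑3‑methylpentanoate | C[C@@H](CCC[C@@H]1Cc2c(O)ccc(O)c2C(=O)O1)OC(=O)C[C@](C)(O)CCO | target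

Total step count: 12. Longest linear sequence: 9 steps (1, 2, 3, 4, 7, 8, 10, 11, 12).

Steps most likely to fail

Step 7. The cascade may stop after the conjugate addition because the C6–O2 bond does not ionise. The ring enol ether may migrate under adventitious TfOH, so that the C3–O2 bond opens and C3 is scrambled. The C3 silyloxy group may be lost by β‑elimination from the open enone. The enone may stay E and take up a second diene instead of closing ring A. The fallback uses known chemistry only, sets out from alkene 4 and rejoins the route at alcohol 17. Epoxidation of 4 (mCPBA, CH2Cl2) would give tert‑butyldimethyl{[(2S)‑5‑(oxiran‑2‑yl)pentan‑2‑yl]oxy}silane F1 as both epoxide epimers. Hydrolytic kinetic resolution (0.55 equiv H2O) would use the (salen)Co(OAc) antipode that hydrates the 2S epimer, expected to be R,R (salen = N,N'‑bis(3,5‑di‑tert‑butylsalicylidene)cyclohexane‑1,2‑diaminate). It would leave tert‑butyldimethyl{[(2S)‑5‑[(2R)‑oxiran‑2‑yl]pentan‑2‑yl]oxy}silane F2 beside (2S,6S)‑6‑(tert‑butyldimethylsilyloxy)heptane‑1,2‑diol F3, which is removed. ortho‑Lithiation of N,N‑diethyl‑2‑methoxybenzamide (s‑BuLi, TMEDA, THF, −78 °C) and BF3·OEt2‑assisted opening of F2 at its CH2 terminus would give N,N‑diethyl‑2‑[(2R,6S)‑6‑(tert‑butyldimethylsilyloxy)‑2‑hydroxyheptyl]‑6‑methoxybenzamide F4. Acid (p‑TsOH·H2O, wet toluene, 90 °C) would close the lactone with loss of the amine and the silyl group to give (3R)‑3‑[(4S)‑4‑hydroxypentyl]‑8‑methoxyisochroman‑1‑one F5. BCl3 (CH2Cl2, −78 → 0 °C) would then cleave the methyl ether next to the carbonyl to give 17.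

Step 11. The phenol, deactivated by the lactone carbonyl and its hydrogen bond, may be oxidised slowly, leaving incomplete conversion. The acylquinone may be over‑oxidised by further water addition, or may tautomerise through C4 with loss of the C3 stereocentre. The fallback sets out from ester 21 and rejoins at hydroquinone 23. para‑Bromination (NBS, MeCN, 0 °C) would give the 5‑bromide (2S)‑5‑[(3R)‑5‑bromo‑8‑hydroxy‑1‑oxoisochroman‑3‑yl]pentan‑2‑yl (3R)‑5‑(benzyloxy)‑3‑hydroxy‑3‑methylpentanoate F6. Miyaura borylation (B2pin2, PdCl2(dppf), KOAc, dioxane, 80 °C) would give the corresponding 5‑pinacolboronate F7. Oxidation (NaBO3·4H2O, THF–H2O, 23 °C) would give 23.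

Step 9. Chemoselectivity may be lost through benzylation of the carboxylate or of the tertiary alkoxide, or through relactonisation of a transient benzyl ester. The fallback sets out from lactone 18 and rejoins at acid 20. Silylation of the tertiary hydroxyl (Et3SiOTf, 2,6‑lutidine, CH2Cl2, 0 °C) would give (4R)‑4‑methyl‑4‑(triethylsilyloxy)oxan‑2‑one F8. Saponification (KOH, H2O–THF) would give potassium (3R)‑5‑hydroxy‑3‑methyl‑3‑(triethylsilyloxy)pentanoate F9, in which only one hydroxyl can react. Benzylation (NaH, BnBr, DMF) and acidification would give (3R)‑5‑(benzyloxy)‑3‑methyl‑3‑(triethylsilyloxy)pentanoic acid F10. AcOH–THF–H2O would remove the silyl group to give 20.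

Further compounds
F1 | step 7 | tert‑butyldimethyl{[(2S)‑5‑(oxiran‑2‑yl)pentan‑2‑yl]oxy}silane (both epoxide epimers) | C[C@@H](CCCC1CO1)O[Si](C)(C)C(C)(C)C
F2 | step 7 | tert‑butyldimethyl{[(2S)‑5‑[(2R)‑oxiran‑2‑yl]pentan‑2‑yl]oxy}silane | C[C@@H](CCC[C@@H]1CO1)O[Si](C)(C)C(C)(C)C
F3 | step 7 | (2S,6S)‑6‑(tert‑butyldimethylsilyloxy)heptane‑1,2‑diol | C[C@@H](CCC[C@H](O)CO)O[Si](C)(C)C(C)(C)C
F4 | step 7 | N,N‑diethyl‑2‑[(2R,6S)‑6‑(tert‑butyldimethylsilyloxy)‑2‑hydroxyheptyl]‑6‑methoxybenzamide | C[C@@H](CCC[C@H](Cc1cccc(OC)c1C(=O)N(CC)CC)O)O[Si](C)(C)C(C)(C)C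
F5 | step 7 | (3R)‑3‑[(4S)‑4‑hydroxypentyl]‑8‑methoxyisochroman‑1‑one | C[C@@H](CCC[C@@H]1Cc2cccc(OC)c2C(=O)O1)O
F6 | step 11 | (2S)‑5‑[(3R)‑5‑bromo‑8‑hydroxy‑1‑oxoisochroman‑3‑yl]pentan‑2‑yl (3R)‑5‑(benzyloxy)‑3‑hydroxy‑3‑methylpentanoate | C[C@@H](CCC[C@@H]1Cc2c(Br)ccc(O)c2C(=O)O1)OC(=O)C[C@](C)(O)CCOCc1ccccc1
F7 | step 11 | (2S)‑5‑[(3R)‑8‑hydroxy‑1‑oxo‑5‑(4,4,5,5‑tetramethyl‑1,3,2‑dioxaborolan‑2‑yl)isochroman‑3‑yl]pentan‑2‑yl (3R)‑5‑(benzyloxy)‑3‑hydroxy‑3‑methylpentanoate | C[C@@H](CCC[C@@H]1Cc2c(B3OC(C)(C)C(C)(C)O3)ccc(O)c2C(=O)O1)OC(=O)C[C@](C)(O)CCOCc1ccccc1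
F8 | step 9 | (4R)‑4‑methyl‑4‑(triethylsilyloxy)oxan‑2‑one | C[C@@]1(O[Si](CC)(CC)CC)CCOC(=O)C1
F9 | step 9 | potassium (3R)‑5‑hydroxy‑3‑methyl‑3‑(triethylsilyloxy)pentanoate | C[C@@](CC(=O)[O-])(O[Si](CC)(CC)CC)CCO.[K+]
F10 | step 9 | (3R)‑5‑(benzyloxy)‑3‑methyl‑3‑(triethylsilyloxy)pentanoic acid | C[C@@](CC(=O)O)(O[Si](CC)(CC)CC)CCOCc1ccccc1
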